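## Structural features

The target is a germacranolide. Germacrane numbering is used throughout: ring C1–C10, C14 the methyl on C10, C15 the oxygenated CH2 on C4, C11(=C13)–C12(=O) the lactone side chain. A (1(10)E,4E)-cyclodeca-1(10),4-diene is trans-fused at C7–C8 to an α-methylene-γ-butyrolactone whose ring oxygen sits on C8. Three contiguous stereocentres, C6 (R, O-isovalerate), C7 (R) and C8 (S), carry O6 and O8 on one face and C11 on the other. The fourth, C3 (R, free OH), lies across C4=C5 from C6. C4=C5 is flanked by three oxygenated allylic carbons (C3, C6, C15) with C15 cis to C6, and O6 and O15 carry the same acyl group. Fragile features are: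
- the strained E,E-1,5-diene (Cope rearrangement on heating, transannular cyclisation in acid);
- the 3-hydroxy-1,5-diene (oxy-Cope with dissociated alkoxides);
- the exo-methylene lactone (Michael acceptor);
- the 1,3-related O3/O15 pair (acyl migration).

The real difficulty is closing the ten-membered ring with two E-trisubstituted alkenes while setting C6/C7/C8. The key step exploits the array O6–C6–C7–C11=C13, with C6 attached to the C4–C5 unsaturation. This is the retron of a [2,3]-Wittig rearrangement, so ring C1–C10 can come from a 13-membered ring that also contains O6 and C13.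

## Logic of the disconnections

33 to 29 (via 32): the O3–Si bond and the lactone C12–O8 bond (with the C12 oxidation level) are cut. The free O3 and the exo-methylene lactone are the most sensitive groups and are made last. The lactone becomes a 2-methylene-1,4-diol whose O8/O12 pair can travel as one acetal (28). The forward steps need an oxidation that touches only the allylic primary alcohol and deprotections that spare two esters.

28 to 27: both ester C–O bonds are cut. Since O6 and O15 carry the same acyl group, one acylation serves, provided O3 is masked.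

27 to 23 (via 25): C4–C15 and C5–H are cut. The C4=C5 alkene with C15 cis to C6 is the anti-addition product of H and C across a C4≡C5 alkyne. This removes one E-alkene from the ring (leaving a cyclodec-1-en-5-yne) and all alkene-geometry problems at C4. The forward step needs O6 as the only free propargylic hydroxyl, hence 23 from 22.

22 to 20 (key): C6–C7 is cut and O6 is reconnected to C13. In one sentence: a [2,3]-Wittig ring contraction of the 13-membered propargyl allyl ether 20 forms C6–C7 and the ten-membered ring. Ring closure is moved to a C–O bond in a less strained ring, C6 becomes CH2, C7 becomes sp2, and the exo-methylene is accounted for. The forward step needs selective deprotonation at C6, face selectivity at C7 relayed from C8, and an O3 that cannot leave from the propargyl anion.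

20 to 17 (via 18): the O–C6 ether bond is cut (C13 alkoxide plus C6 chloride). The two chain ends are then ordinary functional groups. The forward step is a macro-etherification that must beat oligomerisation.

17 to 14 + 15: C3–C4 is cut. This removes C3 (set by catalyst) and three carbons. The aldehyde is β,γ-unsaturated, so the addition must be non-basic.

14 to 11 (via 13): C1–C2 and C10–C14 are cut. The E-trisubstituted C1=C10 alkene comes from a terminal alkyne by syn-carbometalation, and C2–C3 from ethylene oxide. The acetal must tolerate the aluminium reagent.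

11 to 5 (via 10 and 7): C11–C12 and C7–H are cut, again anti-addition of H and C across an alkyne directed by O8. This places C12 cis and C13 trans to C8, the distinction the key step and the lactone both need.

5 to 3 + 4: C8–C9 is cut. C8 is the one stereocentre from which C7 and C6 are later relayed, and it is set by catalysis.

3 to 1: C7–C8 is cut (formyl carbon from DMF), reaching a commercial propargyl ether.

## Other disconnections considered

Alternative 1: (the first that comes to mind) Cut C7–C8 and the lactone C–O bond. The forward step is a chromium(II)- or zinc-mediated intramolecular allylation of the ω-formyl 2-(bromomethyl)enoate A1, giving lactone A2 directly. Grounds against it: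
- The nucleophilic carbon C7 of the allyl metal has the C6 silyloxy group in the β-position, so β-elimination to a diene competes.
- The ring strain is paid in an end-to-end closure.
- The fully oxygenated C4=C5 unit must be built with complete geometry control beforehand.
- The cis/trans sense of the lactone from a ten-membered cyclic transition state is not predictable.

Alternative 2: Cut C8–C9 and take O6 back to a ketone. The forward step is an anionic oxy-Cope ring expansion of the 1,2-divinylcyclohexenol A3 to the cyclodecadienone A4. Grounds against it: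
- The C4=C5 bond has to lie inside the six-membered ring of A3, so it emerges Z in A4, the wrong geometry.
- C8 arrives without oxygen and the lactone carbons are absent.
- The step count after ring formation would exceed that of the chosen plan.

Alternative 3: Cut C6–C7 as in the chosen plan, but close it by a Lewis-acid-promoted carbonyl-ene macrocyclisation of ynal A5 to A6. This is the polar counterpart of the C6–C7 bond formation in germacrene biosynthesis. Grounds against it:
- It is an end-to-end closure of a ten-membered ring, whereas this ene macrocyclisation has support only for larger rings.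
- The ene donor is deactivated by the allylic C8 oxygen.
- The Lewis acid can ionise the allylic and propargylic silyl ethers.
- C12 would still need selective oxidation.
- The Wittig contraction forms the same bond through a five-membered transition state from a ring that is easier to close.

Key step: step 11

Assumptions: compounds 1, 4 and 15 and all named reagents are taken as commercial. The ligand antipodes in steps 2 and 8 are those that give (S)-C8 and (R)-C3; the sense would be verified on 5 and 17 before continuing.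

## Route

Step 1
Reactants: 1 1-methoxy-4-[(prop-2-yn-1-yloxy)methyl]benzene
Product: 3 4-[(4-methoxybenzyl)oxy]but-2-ynal, via lithium acetylide 2 (not isolated)
Conditions: n-BuLi, THF, −78 °C; DMF; inverse quench into aq. KH2PO4/MTBE, 0 °C
Reagents that add atoms: N,N-dimethylformamide, CN(C)C=O
Why: Deprotonation of the terminal alkyne and formylation of the acetylide with DMF; the buffered inverse quench keeps the liberated amine from adding to the ynal; no stereocentre is formed.

Step 2
Reactants: 3 4-[(4-methoxybenzyl)oxy]but-2-ynal; 4 trimethyl[3-(4,4,5,5-tetramethyl-1,3,2-dioxaborolan-2-yl)prop-1-yn-1-yl]silane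
Product: 5 (4S)-1-[(4-methoxybenzyl)oxy]-7-(trimethylsilyl)hepta-2,6-diyn-4-ol
Conditions: Cu(II) isobutyrate (5 mol %), LiOtBu (8 mol %), chiral BIBOP-type bisphosphine (7 mol %), THF, −60 °C; aq. work-up
Reagents that add atoms: none
Why: Copper-catalysed asymmetric propargylation: boron-to-copper exchange gives an allenylcopper that adds through its CH2 terminus (SE2') to the aldehyde, and the chiral bisphosphine selects the aldehyde face to set C8 (S); the silyl cap enforces the homopropargyl product; the reaction type is established for aryl, alkyl and alkenyl aldehydes and is applied here to an ynal.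

Step 3
Reactants: 5 (4S)-1-[(4-methoxybenzyl)oxy]-7-(trimethylsilyl)hepta-2,6-diyn-4-ol
Product: 7 (2Z,4S)-2-iodo-1-[(4-methoxybenzyl)oxy]-7-(trimethylsilyl)hept-2-en-6-yn-4-ol, via sodium alkenylaluminate 6 (not isolated)
Conditions: Red-Al, THF, −20 → 0 °C; EtOAc; I2, THF, −78 °C
Reagents that add atoms: iodine, II
Why: Hydroxyl-directed trans-hydroalumination of a propargylic alcohol: the alkoxyaluminate delivers hydride to the proximal carbon C7 and leaves aluminium on C11 in the five-membered chelate 6; iodinolysis with retention gives the iodide cis to C8, which fixes C13 trans to C8; the silylated alkyne has no directing hydroxyl and should not react.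

Step 4
Reactants: 7 (2Z,4S)-2-iodo-1-[(4-methoxybenzyl)oxy]-7-(trimethylsilyl)hept-2-en-6-yn-4-ol
Product: 10 (2E,4S)-2-(hydroxymethyl)-1-[(4-methoxybenzyl)oxy]hept-2-en-6-yn-4-ol, via dilithio species 8 (not isolated), via silylated diol 9 (not isolated)
Conditions: MeLi (1 equiv), Et2O, −78 °C; t-BuLi (2.1 equiv), −78 °C; CH2O (g), −78 → −20 °C; then MeOH, K2CO3 (cat.), rt
Reagents that add atoms: formaldehyde, C=O
Why: Iodine–lithium exchange on the lithium alkoxide gives the alkoxide-chelated vinyllithium 8 with retention (2-lithioallyl ethers are stable at −78 °C); formaldehyde installs C12 cis to C8; methanolic carbonate then cleaves the alkynyl–silicon bond.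

Step 5
Reactants: 10 (2E,4S)-2-(hydroxymethyl)-1-[(4-methoxybenzyl)oxy]hept-2-en-6-yn-4-ol
Product: 11 (4S)-6-{[(4-methoxybenzyl)oxy]methyl}-2,2-dimethyl-4-(prop-2-yn-1-yl)-4,7-dihydro-1,3-dioxepine
Conditions: Me2C(OMe)2, PPTS (cat.), CH2Cl2, 0 °C → rt
Reagents that add atoms: 2,2-dimethoxypropane, COC(C)(C)OC
Why: Acid-catalysed transketalisation; the cis-2-ene-1,4-diol closes the seven-membered isopropylidene acetal, which ties O8 and O12 in a base-stable group that cannot migrate to O13 and fixes the conformation about C7–C8 for step 11.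

Step 6
Reactants: 11 (4S)-6-{[(4-methoxybenzyl)oxy]methyl}-2,2-dimethyl-4-(prop-2-yn-1-yl)-4,7-dihydro-1,3-dioxepine
Product: 13 (3E)-5-[(4S)-6-{[(4-methoxybenzyl)oxy]methyl}-2,2-dimethyl-4,7-dihydro-1,3-dioxepin-4-yl]-4-methylpent-3-en-1-ol, via alkenylalane 12 (not isolated)
Conditions: Me3Al, Cp2ZrCl2 (cat.), H2O (1 equiv), CH2Cl2, −25 °C; then n-BuLi, THF, −78 °C; ethylene oxide, −78 → 0 °C
Reagents that add atoms: trimethylaluminium, C[Al](C)C; oxirane (ethylene oxide), C1CO1
Why: Zirconium-catalysed Negishi carboalumination adds methyl and aluminium syn across the terminal alkyne (methyl on C10, Al on C1, C9 trans to Al); the derived alkenylalanate opens ethylene oxide with retention, giving the E-trisubstituted C1=C10 alkene and the C2–C3 unit; the water-accelerated variant runs at −25 °C, where the allylic acetal should tolerate Me3Al.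

Step 7
Reactants: 13 (3E)-5-[(4S)-6-{[(4-methoxybenzyl)oxy]methyl}-2,2-dimethyl-4,7-dihydro-1,3-dioxepin-4-yl]-4-methylpent-3-en-1-ol
Product: 14 (3E)-5-[(4S)-6-{[(4-methoxybenzyl)oxy]methyl}-2,2-dimethyl-4,7-dihydro-1,3-dioxepin-4-yl]-4-methylpent-3-enal
Conditions: Dess–Martin periodinane, NaHCO3, CH2Cl2, 0 °C; used crude
Reagents that add atoms: none
Why: Dess–Martin oxidation under buffered, non-basic conditions should give the β,γ-unsaturated aldehyde without migration of the double bond into conjugation.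

Step 8
Reactants: 14 (3E)-5-[(4S)-6-{[(4-methoxybenzyl)oxy]methyl}-2,2-dimethyl-4,7-dihydro-1,3-dioxepin-4-yl]-4-methylpent-3-enal; 15 3-chloroprop-1-yne
Product: 17 (4R,6E)-1-chloro-8-[(4S)-6-{[(4-methoxybenzyl)oxy]methyl}-2,2-dimethyl-4,7-dihydro-1,3-dioxepin-4-yl]-7-methyloct-6-en-2-yn-4-ol, via zinc alkynylide 16 (not isolated)
Conditions: Me2Zn, ProPhenol ligand (20 mol %), Ph3P=O (40 mol %), toluene, 0 °C
Reagents that add atoms: none
Why: Catalytic asymmetric alkynylation: the zinc alkynylide 16 adds to the aldehyde inside the dinuclear zinc–ProPhenol pocket, which selects the face and sets C3 (R); the amine-free medium spares the enolisable aldehyde; the propargylic chloride is carried as the leaving group for step 10.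

Step 9
Reactants: 17 (4R,6E)-1-chloro-8-[(4S)-6-{[(4-methoxybenzyl)oxy]methyl}-2,2-dimethyl-4,7-dihydro-1,3-dioxepin-4-yl]-7-methyloct-6-en-2-yn-4-ol
Product: 18 (4R,6E)-1-chloro-8-[(4S)-6-(hydroxymethyl)-2,2-dimethyl-4,7-dihydro-1,3-dioxepin-4-yl]-7-methyloct-6-en-2-yn-4-ol
Conditions: DDQ, CH2Cl2/pH 7 buffer, 0 °C
Reagents that add atoms: none
Why: Oxidative cleavage of the p-methoxybenzyl ether (hydride abstraction, then hydrolysis of the oxocarbenium ion); the buffer preserves the acetonide, and the chloride and the secondary propargylic alcohol should be inert.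

Step 10
Reactants: 18 (4R,6E)-1-chloro-8-[(4S)-6-(hydroxymethyl)-2,2-dimethyl-4,7-dihydro-1,3-dioxepin-4-yl]-7-methyloct-6-en-2-yn-4-ol
Product: 20 (3R,8S)-6,13-epoxy-8,12-(isopropylidenedioxy)-6,7-secogermacra-1(10)E,7(11)-dien-4-yn-3-ol (13-membered ether; C8 and C13 trans on C7=C11), via disodium dialkoxide 19 (not isolated)
Conditions: NaH (3 equiv), n-Bu4NI (cat.), THF, 0.002 M, slow addition, rt
Reagents that add atoms: none
Why: Intramolecular Williamson etherification under high dilution: the primary allylic C13 alkoxide displaces the halide at propargylic C6 (SN2) to give the 13-membered propargyl allyl ether; the C3 alkoxide cannot reach C6 across the linear alkyne; the sodium counter-ion and room temperature are chosen to avoid anionic oxy-Cope of the 3-oxido-1,5-enyne.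

Step 11
Reactants: 20 (3R,8S)-6,13-epoxy-8,12-(isopropylidenedioxy)-6,7-secogermacra-1(10)E,7(11)-dien-4-yn-3-ol
Product: 22 (3R,6S,7S,8S)-8,12-(isopropylidenedioxy)germacra-1(10)E,11(13)-dien-4-yne-3,6-diol, via dilithio species 21 (not isolated)
Conditions: n-BuLi (2.5 equiv), THF, −78 °C; AcOH/THF quench at −78 °C
Reagents that add atoms: none
Why: The first equivalent of base makes the C3 lithium alkoxide, which cannot leave and so blocks 1,4-elimination from the propargyl anion; the second removes the propargylic, α-oxygenated C6–H, the most acidic C–H, to give 21. A [2,3]-Wittig rearrangement follows through the five-membered envelope C6–O–C13–C11=C7: C6–C7 forms, O–C13 breaks and C11=C13 appears; this transannular ring contraction of a 13-membered propargyl allyl ether is the reaction type used to make ten-membered germacrane rings. The ten-membered carbocycle is closed by 13 → 10 contraction, so its strain is paid in an exothermic carbanion-to-alkoxide step and not in an end-to-end cyclisation. C7 is controlled by C8: the dioxepine holds C9 pseudo-equatorial and the C8–O bond out of the alkene plane, and the carbanion should add to the face anti to that C–O bond, the face carrying H8. C6 is controlled by the envelope: the alkynyl group takes the exo position, which with C8 trans to C13 gives the anti pair (O6 and C11 on opposite ring faces). The step needs C6 over C13 deprotonation (secured by propargylic acidity), [2,3] over [1,2] shift (secured by −78 °C) and facial selectivity (secured by the C8 acetal). The lithium counter-ion and the cold quench keep the product dialkoxide from anionic oxy-Cope rearrangement.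

Step 12
Reactants: 22 (3R,6S,7S,8S)-8,12-(isopropylidenedioxy)germacra-1(10)E,11(13)-dien-4-yne-3,6-diol
Product: 23 (3R,6S,7S,8S)-3-[(tert-butyldimethylsilyl)oxy]-8,12-(isopropylidenedioxy)germacra-1(10)E,11(13)-dien-4-yn-6-ol
Conditions: TBSCl (1.1 equiv), imidazole, DMF, −20 °C
Reagents that add atoms: tert-butyldimethylsilyl chloride, CC(C)(C)[Si](C)(C)Cl
Why: Selective silylation of the less hindered secondary alcohol: C3–OH is flanked by a CH2, C6–OH by the branched C7; this leaves O6 free to direct step 13.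

Step 13
Reactants: 23 (3R,6S,7S,8S)-3-[(tert-butyldimethylsilyl)oxy]-8,12-(isopropylidenedioxy)germacra-1(10)E,11(13)-dien-4-yn-6-ol
Product: 25 (3R,6S,7S,8S)-3-[(tert-butyldimethylsilyl)oxy]-4-iodo-8,12-(isopropylidenedioxy)-15-norgermacra-1(10)E,4Z,11(13)-trien-6-ol (I cis to C6), via sodium alkenylaluminate 24 (not isolated)
Conditions: Red-Al, THF, −20 → 0 °C; EtOAc; I2, −78 °C
Reagents that add atoms: iodine, II
Why: Hydroxyl-directed trans-hydroalumination as in step 3: hydride goes from the O6 aluminate to C5 and aluminium to C4 (chelate 24), then iodinolysis with retention; trans addition across the ring alkyne gives the E ring alkene (C3 trans to C6) with iodine cis to C6 and completes the E,E-1,5-diene.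

Step 14
Reactants: 25 (3R,6S,7S,8S)-3-[(tert-butyldimethylsilyl)oxy]-4-iodo-8,12-(isopropylidenedioxy)-15-norgermacra-1(10)E,4Z,11(13)-trien-6-ol
Product: 27 (3R,6R,7S,8S)-3-[(tert-butyldimethylsilyl)oxy]-8,12-(isopropylidenedioxy)germacra-1(10)E,4E,11(13)-triene-6,15-diol, via dilithio species 26 (not isolated)
Conditions: MeLi (1 equiv), Et2O/THF, −78 °C; t-BuLi (2.1 equiv), −78 °C; CH2O (g), −78 → −40 °C
Reagents that add atoms: formaldehyde, C=O
Why: Iodine–lithium exchange and hydroxymethylation as in step 4; the vinyllithium 26 is chelated by the C6 alkoxide and reacts with retention, placing C15 cis to C6; the whole operation stays below −40 °C, so the 1,5-diene is never heated.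

Step 15
Reactants: 27 (3R,6R,7S,8S)-3-[(tert-butyldimethylsilyl)oxy]-8,12-(isopropylidenedioxy)germacra-1(10)E,4E,11(13)-triene-6,15-diol
Product: 28 (3R,6R,7R,8S)-3-[(tert-butyldimethylsilyl)oxy]-8,12-(isopropylidenedioxy)germacra-1(10)E,4E,11(13)-triene-6,15-diyl bis(3-methylbutanoate)
Conditions: (iPrCH2CO)2O, Et3N, DMAP, CH2Cl2, 0 °C → rt
Reagents that add atoms: 3-methylbutanoic anhydride, CC(C)CC(=O)OC(=O)CC(C)C
Why: DMAP-catalysed acylation of the primary and the secondary allylic alcohol with the same anhydride; no selectivity is needed because O3 is silylated and O8/O12 are in the acetal.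

Step 16
Reactants: 28 (3R,6R,7R,8S)-3-[(tert-butyldimethylsilyl)oxy]-8,12-(isopropylidenedioxy)germacra-1(10)E,4E,11(13)-triene-6,15-diyl bis(3-methylbutanoate)
Product: 29 (3R,6R,7R,8S)-3-[(tert-butyldimethylsilyl)oxy]-8,12-dihydroxygermacra-1(10)E,4E,11(13)-triene-6,15-diyl bis(3-methylbutanoate)
Conditions: PPTS (cat.), MeOH, 0 °C → rt
Reagents that add atoms: none
Why: Acid-catalysed methanolysis of the seven-membered acetonide, which is more labile than the secondary TBS ether and the esters; the acid is weak enough that transannular cyclisation of the diene is not expected.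

Step 17
Reactants: 29 (3R,6R,7R,8S)-3-[(tert-butyldimethylsilyl)oxy]-8,12-dihydroxygermacra-1(10)E,4E,11(13)-triene-6,15-diyl bis(3-methylbutanoate)
Product: 32 (3R,6R,7R,8S)-3-[(tert-butyldimethylsilyl)oxy]-6,15-bis(3-methylbutanoyloxy)germacra-1(10)E,4E,11(13)-trien-12,8-olide, via hydroxy enal 30 (not isolated), via lactol 31 (not isolated)
Conditions: MnO2 (activated, excess), CH2Cl2, rt
Reagents that add atoms: none
Why: Oxidative lactonisation of a 2-methylene-1,4-diol: MnO2 oxidises the only free allylic alcohol to enal 30, the C8 hydroxyl closes lactol 31, and this is oxidised to the lactone; the trans relationship of O8 and C11 set in step 11 gives the trans-fused ring.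

Step 18
Reactants: 32 (3R,6R,7R,8S)-3-[(tert-butyldimethylsilyl)oxy]-6,15-bis(3-methylbutanoyloxy)germacra-1(10)E,4E,11(13)-trien-12,8-olide
Product: 33 (3R,6R,7R,8S)-3-hydroxy-6,15-bis(3-methylbutanoyloxy)germacra-1(10)E,4E,11(13)-trien-12,8-olide (CNP0317194.1)
Conditions: HF·pyridine, pyridine, THF, 0 °C → rt
Reagents that add atoms: none
Why: Fluoride cleavage of the silyl ether in a buffered, weakly acidic medium, which should avoid 1,3-acyl migration from O15 to O3 and conjugate addition to the methylene lactone.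

## Compound list

1 | 1-methoxy-4-[(prop-2-yn-1-yloxy)methyl]benzene | C#CCOCc1ccc(OC)cc1 | starting material
2 | {3-[(4-methoxybenzyl)oxy]prop-1-yn-1-yl}lithium | [Li]C#CCOCc1ccc(OC)cc1 | intermediate
3 | 4-[(4-methoxybenzyl)oxy]but-2-ynal | O=CC#CCOCc1ccc(OC)cc1 | intermediate
4 | trimethyl[3-(4,4,5,5-tetramethyl-1,3,2-dioxaborolan-2-yl)prop-1-yn-1-yl]silane | C[Si](C)(C)C#CCB1OC(C)(C)C(C)(C)O1 | starting material
5 | (4S)-1-[(4-methoxybenzyl)oxy]-7-(trimethylsilyl)hepta-2,6-diyn-4-ol | C[Si](C)(C)C#CC[C@H](O)C#CCOCc1ccc(OC)cc1 | intermediate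
6 | sodium alkenylaluminate from 5 (O8–Al–C11 chelate, two 2-methoxyethoxy ligands on Al) | [Na+].COCCO[Al-]1(OCCOC)O[C@@H](CC#C[Si](C)(C)C)C=C1COCc2ccc(OC)cc2 | intermediate
7 | (2Z,4S)-2-iodo-1-[(4-methoxybenzyl)oxy]-7-(trimethylsilyl)hept-2-en-6-yn-4-ol | C[Si](C)(C)C#CC[C@H](O)/C=C(I)/COCc1ccc(OC)cc1 | intermediate
8 | dilithio species from 7 (lithium alkoxide, Li in place of I) | [Li]O[C@@H](CC#C[Si](C)(C)C)/C=C([Li])/COCc1ccc(OC)cc1 | intermediate
9 | (2E,4S)-2-(hydroxymethyl)-1-[(4-methoxybenzyl)oxy]-7-(trimethylsilyl)hept-2-en-6-yn-4-ol | C[Si](C)(C)C#CC[C@H](O)/C=C(CO)/COCc1ccc(OC)cc1 | intermediate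
10 | (2E,4S)-2-(hydroxymethyl)-1-[(4-methoxybenzyl)oxy]hept-2-en-6-yn-4-ol | C#CC[C@H](O)/C=C(CO)/COCc1ccc(OC)cc1 | intermediate
11 | (4S)-6-{[(4-methoxybenzyl)oxy]methyl}-2,2-dimethyl-4-(prop-2-yn-1-yl)-4,7-dihydro-1,3-dioxepine | C#CC[C@H]1/C=C(/COCc2ccc(OC)cc2)COC(C)(C)O1 | intermediate
12 | (E)-alkenyl(dimethyl)alane from 11 (Me on C10, AlMe2 on C1) | C[Al](C)/C=C(C)/C[C@H]1/C=C(/COCc2ccc(OC)cc2)COC(C)(C)O1 | intermediate
13 | (3E)-5-[(4S)-6-{[(4-methoxybenzyl)oxy]methyl}-2,2-dimethyl-4,7-dihydro-1,3-dioxepin-4-yl]-4-methylpent-3-en-1-ol | OCC/C=C(C)/C[C@H]1/C=C(/COCc2ccc(OC)cc2)COC(C)(C)O1 | intermediate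
14 | (3E)-5-[(4S)-6-{[(4-methoxybenzyl)oxy]methyl}-2,2-dimethyl-4,7-dihydro-1,3-dioxepin-4-yl]-4-methylpent-3-enal | O=CC/C=C(C)/C[C@H]1/C=C(/COCc2ccc(OC)cc2)COC(C)(C)O1 | intermediate
15 | 3-chloroprop-1-yne | C#CCCl | starting material
16 | (3-chloroprop-1-yn-1-yl)(methyl)zinc | C[Zn]C#CCCl | intermediate
17 | (4R,6E)-1-chloro-8-[(4S)-6-{[(4-methoxybenzyl)oxy]methyl}-2,2-dimethyl-4,7-dihydro-1,3-dioxepin-4-yl]-7-methyloct-6-en-2-yn-4-ol | ClCC#C[C@H](O)C/C=C(C)/C[C@H]1/C=C(/COCc2ccc(OC)cc2)COC(C)(C)O1 | intermediate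
18 | (4R,6E)-1-chloro-8-[(4S)-6-(hydroxymethyl)-2,2-dimethyl-4,7-dihydro-1,3-dioxepin-4-yl]-7-methyloct-6-en-2-yn-4-ol | ClCC#C[C@H](O)C/C=C(C)/C[C@H]1/C=C(/CO)COC(C)(C)O1 | intermediate
19 | disodium dialkoxide of 18 | ClCC#C[C@H](O[Na])C/C=C(C)/C[C@H]1/C=C(/CO[Na])COC(C)(C)O1 | intermediate
20 | (3R,8S)-6,13-epoxy-8,12-(isopropylidenedioxy)-6,7-secogermacra-1(10)E,7(11)-dien-4-yn-3-ol (13-membered propargyl allyl ether) | O[C@@H]1C/C=C(C)/C[C@H]2/C=C(/COCC#C1)COC(C)(C)O2 | intermediate
21 | dilithio species of 20 (C3–OLi, C6–Li) | [Li]O[C@@H]1C/C=C(C)/C[C@H]2/C=C(/COC([Li])C#C1)COC(C)(C)O2 | intermediate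
22 | (3R,6S,7S,8S)-8,12-(isopropylidenedioxy)germacra-1(10)E,11(13)-dien-4-yne-3,6-diol | O[C@@H]1C/C=C(C)/C[C@H]2[C@H]([C@H](O)C#C1)C(=C)COC(C)(C)O2 | intermediate
23 | (3R,6S,7S,8S)-3-[(tert-butyldimethylsilyl)oxy]-8,12-(isopropylidenedioxy)germacra-1(10)E,11(13)-dien-4-yn-6-ol | CC(C)(C)[Si](C)(C)O[C@@H]1C/C=C(C)/C[C@H]2[C@H]([C@H](O)C#C1)C(=C)COC(C)(C)O2 | intermediate
24 | sodium alkenylaluminate from 23 (O6–Al–C4 chelate) | [Na+].COCCO[Al-]1(OCCOC)O[C@@H]2/C=C1/[C@H](O[Si](C)(C)C(C)(C)C)C/C=C(C)/C[C@H]3[C@H]2C(=C)COC(C)(C)O3 | intermediate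
25 | (3R,6S,7S,8S)-3-[(tert-butyldimethylsilyl)oxy]-4-iodo-8,12-(isopropylidenedioxy)-15-norgermacra-1(10)E,4Z,11(13)-trien-6-ol | O[C@@H]1/C=C(I)/[C@H](O[Si](C)(C)C(C)(C)C)C/C=C(C)/C[C@H]2[C@H]1C(=C)COC(C)(C)O2 | intermediate
26 | dilithio species from 25 (C6–OLi, C4–Li) | [Li]O[C@@H]1/C=C([Li])/[C@H](O[Si](C)(C)C(C)(C)C)C/C=C(C)/C[C@H]2[C@H]1C(=C)COC(C)(C)O2 | intermediate
27 | (3R,6R,7S,8S)-3-[(tert-butyldimethylsilyl)oxy]-8,12-(isopropylidenedioxy)germacra-1(10)E,4E,11(13)-triene-6,15-diol | O[C@@H]1/C=C(CO)/[C@H](O[Si](C)(C)C(C)(C)C)C/C=C(C)/C[C@H]2[C@H]1C(=C)COC(C)(C)O2 | intermediate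
28 | (3R,6R,7R,8S)-3-[(tert-butyldimethylsilyl)oxy]-8,12-(isopropylidenedioxy)germacra-1(10)E,4E,11(13)-triene-6,15-diyl bis(3-methylbutanoate) | CC(C)CC(=O)O[C@@H]1/C=C(COC(=O)CC(C)C)/[C@H](O[Si](C)(C)C(C)(C)C)C/C=C(C)/C[C@H]2[C@H]1C(=C)COC(C)(C)O2 | intermediate
29 | (3R,6R,7R,8S)-3-[(tert-butyldimethylsilyl)oxy]-8,12-dihydroxygermacra-1(10)E,4E,11(13)-triene-6,15-diyl bis(3-methylbutanoate) | CC(C)CC(=O)O[C@@H]1/C=C(COC(=O)CC(C)C)/[C@H](O[Si](C)(C)C(C)(C)C)C/C=C(C)/C[C@H](O)[C@H]1C(=C)CO | intermediate
30 | 12-oxo analogue of 29 (hydroxy enal) | CC(C)CC(=O)O[C@@H]1/C=C(COC(=O)CC(C)C)/[C@H](O[Si](C)(C)C(C)(C)C)C/C=C(C)/C[C@H](O)[C@H]1C(=C)C=O | intermediate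
31 | lactol of 30 (12-hydroxy-8,12-epoxide, both C12 epimers) | C=C1C(O)O[C@H]2C/C(C)=C/C[C@@H](O[Si](C)(C)C(C)(C)C)/C(COC(=O)CC(C)C)=C/[C@@H](OC(=O)CC(C)C)[C@H]12 | intermediate
32 | (3R,6R,7R,8S)-3-[(tert-butyldimethylsilyl)oxy]-6,15-bis(3-methylbutanoyloxy)germacra-1(10)E,4E,11(13)-trien-12,8-olide | C=C1C(=O)O[C@H]2C/C(C)=C/C[C@@H](O[Si](C)(C)C(C)(C)C)/C(COC(=O)CC(C)C)=C/[C@@H](OC(=O)CC(C)C)[C@H]12 | intermediate
33 | (3R,6R,7R,8S)-3-hydroxy-6,15-bis(3-methylbutanoyloxy)germacra-1(10)E,4E,11(13)-trien-12,8-olide (CNP0317194.1) | C=C1C(=O)O[C@H]2C/C(C)=C/C[C@@H](O)/C(COC(=O)CC(C)C)=C/[C@@H](OC(=O)CC(C)C)[C@H]12 | target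

## Step count and least certain steps

Total step count: 18. Longest linear sequence: 18 steps, from 1 to 33 (4 and 15 enter as commercial partners).

Step 11 (key step). Most likely to go wrong: competing deprotonation at the allylic C13 or C12 positions, because the C3 alkoxide lowers the acidity of C6–H; a [1,2]-shift; or addition to the wrong face of C7 if the dioxepine does not hold C9 pseudo-equatorial. Fallback: close the ten-membered ring at the same C6–C7 bond by a chromium(II)-mediated Nozaki–Hiyama allylation, setting out from 14 and returning at 23.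
- 14 is alkynylated as in step 8 with triethyl(prop-2-yn-1-yloxy)silane to give the propargylic alcohol F1.
- Silylation (TBSCl, imidazole) gives the bis-silyl ether F2.
- DDQ gives the allylic alcohol F3.
- CBr4/PPh3 gives the allylic bromide F4.
- Swern oxidation, which converts a primary triethylsilyl ether directly into the aldehyde, gives the bromo ynal F5.
- CrCl2 in THF at high dilution then adds the allylchromium through C7 to the ynal (anti selectivity through the chair transition state) to give 23.

Step 10. Most likely to go wrong: oligomerisation instead of 13-membered ring closure, and side reactions of the unprotected C3 alkoxide (intermolecular alkylation, isomerisation of the propargylic halide). Fallback: form the C13–O–C6 ether bimolecularly and close the ring by ring-closing alkyne metathesis, which is reversible and suited to 13-membered cycloalkynes, setting out from 14 and returning at 20.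
- 14 is alkynylated as in step 8 with propyne to give the propynyl carbinol F6.
- TESCl/imidazole gives the silyl ether F7.
- DDQ gives the allylic alcohol F8.
- NaH and 1-bromobut-2-yne give the but-2-ynyl ether F9.
- A molybdenum alkylidyne catalyst (5 Å molecular sieves, toluene) closes the 13-membered cycloalkyne F10 with loss of but-2-yne.
- TBAF removes the silyl group to give 20.

Step 8. Most likely to go wrong: isomerisation or self-aldol reaction of the β,γ-unsaturated aldehyde under the zinc alkoxide conditions, or low enantioselectivity with the chloro alkyne. Fallback: set C3 by reduction instead of addition, setting out from 14 and returning at 17.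
- The lithium acetylide of 15 (n-BuLi, −78 °C, CeCl3) adds to 14 to give the epimeric alcohols F11.
- Dess–Martin oxidation gives the ynone F12.
- Asymmetric transfer hydrogenation (Ru(II)–TsDPEN, 2-propanol) gives 17.

Step 2. Most likely to go wrong: conjugate addition of the copper alkoxide or allenylcopper to the ynal, or low enantioselectivity, because ynals are outside the usual aldehyde scope. Fallback: set out from 3 and return at 5.
- A zinc-mediated Barbier propargylation with 3-bromo-1-(trimethylsilyl)prop-1-yne gives the racemic alcohol F13.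
- Dess–Martin oxidation gives the ynone F14.
- Corey–Bakshi–Shibata reduction (oxazaborolidine, catecholborane, −78 °C) gives 5.

Step 14. Most likely to go wrong: loss of the vinyllithium by β-elimination of the C3 silyloxy group or by proton transfer before it meets formaldehyde, since the anion sits in a strained E-cycloalkene. Fallback: introduce C15 by palladium catalysis, setting out from 25 and returning at 27.
- Carbonylative lactonisation (Pd(PPh3)2Cl2, CO 1 atm, K2CO3, THF, rt) gives the 15,6-butenolide F15.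
- DIBAL-H (CH2Cl2, −78 °C) reduces it to the diol 27.

## Further compounds

F1 | step 11 | (4R,6E)-8-[(4S)-6-{[(4-methoxybenzyl)oxy]methyl}-2,2-dimethyl-4,7-dihydro-1,3-dioxepin-4-yl]-7-methyl-1-[(triethylsilyl)oxy]oct-6-en-2-yn-4-ol | CC[Si](CC)(CC)OCC#C[C@H](O)C/C=C(C)/C[C@H]1/C=C(/COCc2ccc(OC)cc2)COC(C)(C)O1
F2 | step 11 | 4-O-tert-butyldimethylsilyl ether of F1 | CC[Si](CC)(CC)OCC#C[C@H](O[Si](C)(C)C(C)(C)C)C/C=C(C)/C[C@H]1/C=C(/COCc2ccc(OC)cc2)COC(C)(C)O1
F3 | step 11 | allylic alcohol from F2 (p-methoxybenzyl group removed) | CC[Si](CC)(CC)OCC#C[C@H](O[Si](C)(C)C(C)(C)C)C/C=C(C)/C[C@H]1/C=C(/CO)COC(C)(C)O1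
F4 | step 11 | allylic bromide from F3 | CC[Si](CC)(CC)OCC#C[C@H](O[Si](C)(C)C(C)(C)C)C/C=C(C)/C[C@H]1/C=C(/CBr)COC(C)(C)O1
F5 | step 11 | (4R,6E)-8-[(4S)-6-(bromomethyl)-2,2-dimethyl-4,7-dihydro-1,3-dioxepin-4-yl]-4-[(tert-butyldimethylsilyl)oxy]-7-methyloct-6-en-2-ynal | O=CC#C[C@H](O[Si](C)(C)C(C)(C)C)C/C=C(C)/C[C@H]1/C=C(/CBr)COC(C)(C)O1
F6 | step 10 | (4R,6E)-8-[(4S)-6-{[(4-methoxybenzyl)oxy]methyl}-2,2-dimethyl-4,7-dihydro-1,3-dioxepin-4-yl]-7-methyloct-6-en-2-yn-4-ol | CC#C[C@H](O)C/C=C(C)/C[C@H]1/C=C(/COCc2ccc(OC)cc2)COC(C)(C)O1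
F7 | step 10 | 4-O-triethylsilyl ether of F6 | CC#C[C@H](O[Si](CC)(CC)CC)C/C=C(C)/C[C@H]1/C=C(/COCc2ccc(OC)cc2)COC(C)(C)O1
F8 | step 10 | allylic alcohol from F7 (p-methoxybenzyl group removed) | CC#C[C@H](O[Si](CC)(CC)CC)C/C=C(C)/C[C@H]1/C=C(/CO)COC(C)(C)O1
F9 | step 10 | but-2-yn-1-yl ether of F8 | CC#C[C@H](O[Si](CC)(CC)CC)C/C=C(C)/C[C@H]1/C=C(/COCC#CC)COC(C)(C)O1
F10 | step 10 | 3-O-triethylsilyl ether of 20 | CC[Si](CC)(CC)O[C@@H]1C/C=C(C)/C[C@H]2/C=C(/COCC#C1)COC(C)(C)O2
F11 | step 8 | C4-epimeric mixture of 17 | ClCC#CC(O)C/C=C(C)/C[C@H]1/C=C(/COCc2ccc(OC)cc2)COC(C)(C)O1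
F12 | step 8 | (6E)-1-chloro-8-[(4S)-6-{[(4-methoxybenzyl)oxy]methyl}-2,2-dimethyl-4,7-dihydro-1,3-dioxepin-4-yl]-7-methyloct-6-en-2-yn-4-one | ClCC#CC(=O)C/C=C(C)/C[C@H]1/C=C(/COCc2ccc(OC)cc2)COC(C)(C)O1
F13 | step 2 | racemic 1-[(4-methoxybenzyl)oxy]-7-(trimethylsilyl)hepta-2,6-diyn-4-ol | C[Si](C)(C)C#CCC(O)C#CCOCc1ccc(OC)cc1
F14 | step 2 | 1-[(4-methoxybenzyl)oxy]-7-(trimethylsilyl)hepta-2,6-diyn-4-one | C[Si](C)(C)C#CCC(=O)C#CCOCc1ccc(OC)cc1
F15 | step 14 | (3R,6R,7R,8S)-3-[(tert-butyldimethylsilyl)oxy]-8,12-(isopropylidenedioxy)germacra-1(10)E,4Z,11(13)-trien-15,6-olide | O=C1O[C@@H]2/C=C1/[C@H](O[Si](C)(C)C(C)(C)C)C/C=C(C)/C[C@H]3[C@H]2C(=C)COC(C)(C)O3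
A1 | alternative 1 | methyl 2-(bromomethyl)-4,7-bis[(tert-butyldimethylsilyl)oxy]-6-{[(tert-butyldimethylsilyl)oxy]methyl}-10-methyl-12-oxododeca-2,5,9-trienoate (C6 and C3 configured as in the target) | COC(=O)/C(CBr)=C/[C@H](O[Si](C)(C)C(C)(C)C)/C=C(CO[Si](C)(C)C(C)(C)C)/[C@H](O[Si](C)(C)C(C)(C)C)C/C=C(C)/CC=O
A2 | alternative 1 | 3,6,15-tris-O-(tert-butyldimethylsilyl) derivative of the target triol lactone | C=C1C(=O)O[C@H]2C/C(C)=C/C[C@@H](O[Si](C)(C)C(C)(C)C)/C(CO[Si](C)(C)C(C)(C)C)=C/[C@@H](O[Si](C)(C)C(C)(C)C)[C@H]12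
A3 | alternative 2 | 1-ethenyl-4-[(tert-butyldimethylsilyl)oxy]-3-{[(tert-butyldimethylsilyl)oxy]methyl}-6-(prop-1-en-2-yl)cyclohex-2-en-1-ol | C=C[C@@]1(O)C=C(CO[Si](C)(C)C(C)(C)C)[C@H](O[Si](C)(C)C(C)(C)C)C[C@@H]1C(C)=C
A4 | alternative 2 | (2Z,6E)-4-[(tert-butyldimethylsilyl)oxy]-3-{[(tert-butyldimethylsilyl)oxy]methyl}-7-methylcyclodeca-2,6-dien-1-one | O=C1/C=C(CO[Si](C)(C)C(C)(C)C)\[C@H](O[Si](C)(C)C(C)(C)C)C/C=C(C)/CCC1
A5 | alternative 3 | (4R,6E,9S)-4,9-bis[(tert-butyldimethylsilyl)oxy]-7,11-dimethyldodeca-6,10-dien-2-ynal | O=CC#C[C@H](O[Si](C)(C)C(C)(C)C)C/C=C(C)/C[C@H](O[Si](C)(C)C(C)(C)C)C=C(C)C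
A6 | alternative 3 | 3,8-bis[(tert-butyldimethylsilyl)oxy]germacra-1(10)E,11(13)-dien-4-yn-6-ol (configured as 22) | O[C@@H]1C#C[C@H](O[Si](C)(C)C(C)(C)C)C/C=C(C)/C[C@H](O[Si](C)(C)C(C)(C)C)[C@H]1C(C)=C
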